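**Plan**

- Retrosynthesis: after removal of the protecting groups and the C7 methyl, ring A is cut at C3a–C7a and C6–C7. This returns a 2,4-disubstituted furan whose C2 chain ends in an ethynyl ether on the benzylic oxygen O1.
- Feature that allows this cut: ring A carries oxygen on the neighbouring carbons C7a (O1, shared with ring B) and C7 (OMe). This is the pattern left when a furan is converted into a phenol by an alkyne tethered through an ynol ether.
- Further cuts: O1–C(sp) (alcohol plus trichloroethylene), C5–C1′ (furyllithium plus lactate Weinreb amide), C2–C3 (syn-aldol of a furylacetyl imide with the benzylated aldehyde).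
- Forward: the aldol joins the two halves, the imide carbonyl becomes the C3 methyl, and the diol side chain is built on furan C4. One gold step then closes ring B (C3a–C7a) and ring A (C6–C7); O-methylation and deprotection finish.
- Stereochemistry: C2 and C3 come from the (S)-4-benzyloxazolidinone aldol and are not touched again. C2′ comes from ethyl (S)-lactate and C1′ from chelation-controlled Zn(BH4)2 reduction.
- The side chain is attached before the alkyne is made, because the butyllithium needed for the ynol ether would not spare a bromofuran.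

Key step: step 15

Remark: atom labels (O1, C2, C3, C3a–C7a, C1′, C2′) are those of the target and are used for the same atoms in every precursor; 1, 3, 6 and 10 are taken as commercial.

**Route**

Step 1
Reactants: 1 3-hydroxy-4,5-dimethoxybenzaldehyde
Product: 2 3-(benzyloxy)-4,5-dimethoxybenzaldehyde
Conditions: BnBr, K2CO3, DMF, rt
Reagents that add atoms: benzyl bromide, BrCc1ccccc1
Why: Williamson ether synthesis on the only phenol gives a benzyl ether that should survive the boron aldol, the hydride, organolithium and gold steps and is removed last by hydrogenolysis.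

Step 2
Reactants: 3 ethyl (S)-lactate
Product: 4 ethyl (S)-2-(triethylsilyloxy)propanoate
Conditions: Et3SiCl, imidazole, CH2Cl2, 0 °C → rt
Reagents that add atoms: chlorotriethylsilane, CC[Si](Cl)(CC)CC
Why: O-silylation of the secondary alcohol leaves the lactate stereocentre untouched and gives an ether that withstands organomagnesium and organolithium reagents but falls off in dilute acid.

Step 3
Reactants: 4 ethyl (S)-2-(triethylsilyloxy)propanoate
Product: 5 (S)-N-methoxy-N-methyl-2-(triethylsilyloxy)propanamide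
Conditions: MeNHOMe·HCl, i-PrMgCl, THF, −20 → 0 °C
Reagents that add atoms: N,O-dimethylhydroxylamine hydrochloride, CNOC.Cl
Why: Weinreb amide formation by aminolysis of the ester with the magnesium amide made in the flask, a standard conversion of O-silyl lactates that should not erode the α-stereocentre at this temperature.

Step 4
Reactants: 6 4-bromo-2-furaldehyde
Product: 8 2-(4-bromofuran-2-yl)acetonitrile, via tosylvinyl formamide 7 (not isolated)
Conditions: TosMIC, t-BuOK, DME, −40 °C; then MeOH, reflux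
Reagents that add atoms: p-toluenesulfonylmethyl isocyanide (TosMIC), Cc1ccc(cc1)S(=O)(=O)C[N+]#[C-]
Why: van Leusen reductive cyanation, in which the TosMIC anion adds to the aldehyde, the oxazoline opens to the N-formyl enamide and methanol then removes formyl and sulfinate, homologates ArCHO to ArCH2CN in one pot.

Step 5
Reactants: 8 2-(4-bromofuran-2-yl)acetonitrile
Product: 9 2-(4-bromofuran-2-yl)acetic acid
Conditions: KOH, EtOH–H2O, reflux; then aq. HCl
Reagents that add atoms: potassium hydroxide, [K+].[OH-]; water, O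
Why: alkaline nitrile hydrolysis, to which the furan ring and its bromine are inert.

Step 6
Reactants: 9 2-(4-bromofuran-2-yl)acetic acid; 10 (S)-4-benzyl-2-oxazolidinone
Product: 12 (S)-4-benzyl-3-[2-(4-bromofuran-2-yl)acetyl]oxazolidin-2-one, via mixed pivalic anhydride 11 (not isolated)
Conditions: t-BuCOCl, Et3N, THF, −20 °C; then LiCl, 10, −20 °C → rt
Reagents that add atoms: none
Why: N-acylation of the oxazolidinone through the mixed pivalic anhydride, with LiCl and Et3N making the auxiliary nucleophilic enough, is the usual mild way to arylacetyl imides.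

Step 7
Reactants: 12 (S)-4-benzyl-3-[2-(4-bromofuran-2-yl)acetyl]oxazolidin-2-one; 2 3-(benzyloxy)-4,5-dimethoxybenzaldehyde
Product: 14 (S)-4-benzyl-3-[(2R,3S)-3-(3-benzyloxy-4,5-dimethoxyphenyl)-2-(4-bromofuran-2-yl)-3-hydroxypropanoyl]oxazolidin-2-one, via dibutylboron enolate 13 (not isolated)
Conditions: Bu2BOTf, i-Pr2NEt, CH2Cl2, −78 → 0 °C; 2, −78 → 0 °C; pH 7 buffer, MeOH, H2O2, 0 °C
Reagents that add atoms: none
Why: Evans syn-aldol reaction in which the Z boron enolate adds through a Zimmerman–Traxler chair from the face away from the benzyl group of the (S)-auxiliary, which should set the carbinol carbon (future C2) as S and the furyl-bearing carbon (future C3) as R in a syn relationship that becomes trans in ring B.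

Step 8
Reactants: 14 the aldol adduct
Product: 15 (1S,2R)-1-(3-benzyloxy-4,5-dimethoxyphenyl)-2-(4-bromofuran-2-yl)propane-1,3-diol
Conditions: LiBH4, MeOH (1 equiv), THF, 0 °C
Reagents that add atoms: none
Why: reductive cleavage of the N-acyl oxazolidinone by LiBH4 frees the auxiliary and should give the 1,3-diol at low temperature before retro-aldol or epimerisation of the acidic α-position can compete.

Step 9
Reactants: 15 the 1,3-diol
Product: 16 (2R,3S)-3-(3-benzyloxy-4,5-dimethoxyphenyl)-2-(4-bromofuran-2-yl)-3-hydroxypropyl 4-methylbenzenesulfonate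
Conditions: TsCl, Et3N, DMAP (cat.), CH2Cl2, 0 °C
Reagents that add atoms: p-toluenesulfonyl chloride, Cc1ccc(cc1)S(=O)(=O)Cl
Why: selective sulfonylation of the primary hydroxyl, the secondary benzylic one being flanked by the aryl ring and a branched carbon.

Step 10
Reactants: 16 the primary tosylate
Product: 17 (1S,2R)-1-(3-benzyloxy-4,5-dimethoxyphenyl)-2-(4-bromofuran-2-yl)propan-1-ol
Conditions: LiEt3BH, THF, 0 °C → rt
Reagents that add atoms: none
Why: SN2 displacement of the primary tosylate by hydride turns the former carbonyl carbon into the C3 methyl group, and the furyl bromide should not be reduced by LiEt3BH at this temperature.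

Step 11
Reactants: 17 the bromofuryl alcohol; 5 (S)-N-methoxy-N-methyl-2-(triethylsilyloxy)propanamide
Product: 20 (S)-1-{5-[(1S,2R)-1-(3-benzyloxy-4,5-dimethoxyphenyl)-1-hydroxypropan-2-yl]furan-3-yl}-2-hydroxypropan-1-one, via dilithiated furyl alkoxide 18 (not isolated), via silyl-protected ketone 19 (not isolated)
Conditions: n-BuLi (2.1 equiv), THF, −78 °C; 5, −78 → −40 °C; aq. NH4Cl; then AcOH–THF–H2O (3:1:1), rt
Reagents that add atoms: none
Why: deprotonation and bromine–lithium exchange give a 3-furyllithium that is stable at −78 °C and is acylated once by the Weinreb amide through its chelated tetrahedral adduct, so the lactate stereocentre arrives unchanged, and dilute acid then removes the silyl group to free the α-hydroxyl needed for chelation.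

Step 12
Reactants: 20 the α-hydroxy ketone
Product: 21 (1R,2S)-1-{5-[(1S,2R)-1-(3-benzyloxy-4,5-dimethoxyphenyl)-1-hydroxypropan-2-yl]furan-3-yl}propane-1,2-diol
Conditions: Zn(BH4)2, Et2O, −20 → 0 °C
Reagents that add atoms: none
Why: chelation-controlled (Cram chelate) reduction, in which zinc bridges the ketone and the α-hydroxyl and hydride enters from the side of the α-hydrogen, should give the anti diol with C1′ as R next to the lactate-derived S centre.

Step 13
Reactants: 21 the triol
Product: 22 (1S,2R)-1-(3-benzyloxy-4,5-dimethoxyphenyl)-2-{4-[(4R,5S)-2,2,5-trimethyl-1,3-dioxolan-4-yl]furan-2-yl}propan-1-ol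
Conditions: Me2C(OMe)2, pyridinium p-toluenesulfonate (cat.), CH2Cl2, rt
Reagents that add atoms: 2,2-dimethoxypropane, COC(C)(C)OC
Why: acid-catalysed transketalisation closes the dioxolane on the 1,2-diol only, since the isolated benzylic hydroxyl can form no cyclic ketal, and so leaves free exactly the oxygen that is to carry the alkyne.

Step 14
Reactants: 22 the acetonide alcohol
Product: 26 2-[(1S,2R)-1-(3-benzyloxy-4,5-dimethoxyphenyl)-1-(ethynyloxy)propan-2-yl]-4-[(4R,5S)-2,2,5-trimethyl-1,3-dioxolan-4-yl]furan, via potassium alkoxide 23 (not isolated), via dichlorovinyl ether 24 (not isolated), via lithium alkynyl ether 25 (not isolated)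
Conditions: KH, THF, 0 °C; Cl2C=CHCl, −40 °C → rt; then n-BuLi (2.4 equiv), −78 → −40 °C; MeOH, −78 °C; cold work-up, used at once
Reagents that add atoms: trichloroethylene, ClC=C(Cl)Cl
Why: the dichlorovinyl ether route to terminal ynol ethers, in which the potassium alkoxide adds to dichloroacetylene formed in the flask and butyllithium then eliminates HCl and exchanges the remaining chlorine, is established for secondary alcohols and is possible here because the molecule no longer holds an aryl bromide that butyllithium would attack.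

Step 15
Reactants: 26 the furyl ynol ether
Product: 29 (2S,3S)-2-(3-benzyloxy-4,5-dimethoxyphenyl)-3-methyl-5-[(4R,5S)-2,2,5-trimethyl-1,3-dioxolan-4-yl]-2,3-dihydrobenzofuran-7-ol, via oxepine 27 (not isolated), via arene oxide 28 (not isolated)
Conditions: Ph3PAuNTf2 (3 mol %), CH2Cl2, −20 °C → rt
Reagents that add atoms: none
Why: Ph3PAuNTf2 (cationic monovalent gold) polarises the ethynyl ether as a gold ketene-oxonium so that the oxygen-bearing carbon is the electrophile, furan C2 attacks it in a 5-exo-dig sense (bond C3a–C7a, ring B) to give a cyclopropyl gold carbenoid that opens the furan to a (Z)-dienal gold carbene, and the aldehyde oxygen then closes on the carbene carbon to release the catalyst and oxepine 27. Ring A arises by 6π-electrocyclisation of 27 (bond C6–C7) to arene oxide 28, which opens towards the cation stabilised by O1 at C7a and so leaves the hydroxyl on C7, the former terminal alkyne carbon. The closest known reaction is the gold-catalysed furan–yne phenol synthesis, which with ynol ether tethers of this length gives 2,3-dihydrobenzofuran-7-ols. No stereocentre is formed and no bond to C2 or C3 is broken, so the aldol-derived (2S,3S) trans relationship is carried into ring B unchanged. The step needs chemoselectivity for the furan over the trioxygenated arene and speed relative to ionisation or sigmatropic loss of the benzylic ynol ether: the furan reaches the alkyne through an exo five-membered transition state whereas the arene could only close a ring endo to its own π bond, and the low temperature and the non-acidic catalyst should keep the benzylic C–O bond intact. The dioxolane side chain on furan C4 (future C5) is a spectator.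

Step 16
Reactants: 29 the dihydrobenzofuran-7-ol
Product: 30 (2S,3S)-2-(3-benzyloxy-4,5-dimethoxyphenyl)-7-methoxy-3-methyl-5-[(4R,5S)-2,2,5-trimethyl-1,3-dioxolan-4-yl]-2,3-dihydrobenzofuran
Conditions: MeI, K2CO3, acetone, 40 °C
Reagents that add atoms: iodomethane, CI
Why: Williamson methylation of the only free phenol installs the C7 methoxyl.

Step 17
Reactants: 30 the methyl ether acetonide
Product: 31 (1R,2S)-1-[(2S,3S)-2-(3-benzyloxy-4,5-dimethoxyphenyl)-7-methoxy-3-methyl-2,3-dihydrobenzofuran-5-yl]propane-1,2-diol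
Conditions: AcOH–H2O (4:1), 40 °C
Reagents that add atoms: none
Why: acid hydrolysis of the acetonide proceeds through the ketal carbon and not through the benzylic C1′–O or C2–O1 bonds, so dilute acetic acid should free the diol without epimerisation.

Step 18
Reactants: 31 the benzyl-protected diol
Product: 32 (1R,2S)-1-[(2S,3S)-2-(3-hydroxy-4,5-dimethoxyphenyl)-7-methoxy-3-methyl-2,3-dihydrobenzofuran-5-yl]propane-1,2-diol
Conditions: H2 (1 atm), 10% Pd/C, EtOAc, rt
Reagents that add atoms: none
Why: hydrogenolysis of the aryl benzyl ether under neutral conditions is much faster than cleavage of the benzylic C2–O1 and C1′–OH bonds, so it should unmask the phenol and leave the target.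

**Compound list**

1 | 3-hydroxy-4,5-dimethoxybenzaldehyde | COc1cc(C=O)cc(O)c1OC | starting material
2 | 3-(benzyloxy)-4,5-dimethoxybenzaldehyde | COc1cc(C=O)cc(OCc2ccccc2)c1OC | intermediate
3 | ethyl (S)-lactate | CCOC(=O)[C@H](C)O | starting material
4 | ethyl (S)-2-(triethylsilyloxy)propanoate | CCOC(=O)[C@H](C)O[Si](CC)(CC)CC | intermediate
5 | (S)-N-methoxy-N-methyl-2-(triethylsilyloxy)propanamide | CON(C)C(=O)[C@H](C)O[Si](CC)(CC)CC | intermediate
6 | 4-bromo-2-furaldehyde | O=Cc1cc(Br)co1 | starting material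
7 | N-[2-(4-bromofuran-2-yl)-1-tosylethenyl]formamide (as its potassium salt) | O=CNC(=Cc1cc(Br)co1)S(=O)(=O)c1ccc(C)cc1 | intermediate (not isolated)
8 | 2-(4-bromofuran-2-yl)acetonitrile | N#CCc1cc(Br)co1 | intermediate
9 | 2-(4-bromofuran-2-yl)acetic acid | OC(=O)Cc1cc(Br)co1 | intermediate
10 | (S)-4-benzyl-2-oxazolidinone | O=C1OC[C@H](Cc2ccccc2)N1 | starting material
11 | 2-(4-bromofuran-2-yl)acetic pivalic anhydride | CC(C)(C)C(=O)OC(=O)Cc1cc(Br)co1 | intermediate (not isolated)
12 | (S)-4-benzyl-3-[2-(4-bromofuran-2-yl)acetyl]oxazolidin-2-one | O=C1OC[C@H](Cc2ccccc2)N1C(=O)Cc3cc(Br)co3 | intermediate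
13 | (S)-4-benzyl-3-[(Z)-2-(4-bromofuran-2-yl)-1-(dibutylboryloxy)ethenyl]oxazolidin-2-one | CCCCB(CCCC)O/C(=C\c1cc(Br)co1)N2C(=O)OC[C@@H]2Cc3ccccc3 | intermediate (not isolated)
14 | (S)-4-benzyl-3-[(2R,3S)-3-(3-benzyloxy-4,5-dimethoxyphenyl)-2-(4-bromofuran-2-yl)-3-hydroxypropanoyl]oxazolidin-2-one | COc1cc([C@@H](O)[C@@H](C(=O)N2C(=O)OC[C@@H]2Cc3ccccc3)c4cc(Br)co4)cc(OCc5ccccc5)c1OC | intermediate
15 | (1S,2R)-1-(3-benzyloxy-4,5-dimethoxyphenyl)-2-(4-bromofuran-2-yl)propane-1,3-diol | COc1cc([C@@H](O)[C@@H](CO)c2cc(Br)co2)cc(OCc3ccccc3)c1OC | intermediate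
16 | (2R,3S)-3-(3-benzyloxy-4,5-dimethoxyphenyl)-2-(4-bromofuran-2-yl)-3-hydroxypropyl 4-methylbenzenesulfonate | COc1cc([C@@H](O)[C@@H](COS(=O)(=O)c2ccc(C)cc2)c3cc(Br)co3)cc(OCc4ccccc4)c1OC | intermediate
17 | (1S,2R)-1-(3-benzyloxy-4,5-dimethoxyphenyl)-2-(4-bromofuran-2-yl)propan-1-ol | COc1cc([C@@H](O)[C@@H](C)c2cc(Br)co2)cc(OCc3ccccc3)c1OC | intermediate
18 | lithium (1S,2R)-1-(3-benzyloxy-4,5-dimethoxyphenyl)-2-(4-lithiofuran-2-yl)propan-1-olate | COc1cc([C@@H](O[Li])[C@@H](C)c2cc([Li])co2)cc(OCc3ccccc3)c1OC | intermediate (not isolated)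
19 | (S)-1-{5-[(1S,2R)-1-(3-benzyloxy-4,5-dimethoxyphenyl)-1-hydroxypropan-2-yl]furan-3-yl}-2-(triethylsilyloxy)propan-1-one | COc1cc([C@@H](O)[C@@H](C)c2cc(C(=O)[C@H](C)O[Si](CC)(CC)CC)co2)cc(OCc3ccccc3)c1OC | intermediate (not isolated)
20 | (S)-1-{5-[(1S,2R)-1-(3-benzyloxy-4,5-dimethoxyphenyl)-1-hydroxypropan-2-yl]furan-3-yl}-2-hydroxypropan-1-one | COc1cc([C@@H](O)[C@@H](C)c2cc(C(=O)[C@H](C)O)co2)cc(OCc3ccccc3)c1OC | intermediate
21 | (1R,2S)-1-{5-[(1S,2R)-1-(3-benzyloxy-4,5-dimethoxyphenyl)-1-hydroxypropan-2-yl]furan-3-yl}propane-1,2-diol | COc1cc([C@@H](O)[C@@H](C)c2cc([C@@H](O)[C@H](C)O)co2)cc(OCc3ccccc3)c1OC | intermediate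
22 | (1S,2R)-1-(3-benzyloxy-4,5-dimethoxyphenyl)-2-{4-[(4R,5S)-2,2,5-trimethyl-1,3-dioxolan-4-yl]furan-2-yl}propan-1-ol | COc1cc([C@@H](O)[C@@H](C)c2cc([C@H]3OC(C)(C)O[C@H]3C)co2)cc(OCc4ccccc4)c1OC | intermediate
23 | potassium alkoxide of 22 | COc1cc([C@@H](O[K])[C@@H](C)c2cc([C@H]3OC(C)(C)O[C@H]3C)co2)cc(OCc4ccccc4)c1OC | intermediate (not isolated)
24 | 2-{(1S,2R)-1-(3-benzyloxy-4,5-dimethoxyphenyl)-1-[(E)-1,2-dichlorovinyloxy]propan-2-yl}-4-[(4R,5S)-2,2,5-trimethyl-1,3-dioxolan-4-yl]furan | COc1cc([C@@H](O/C(Cl)=C\Cl)[C@@H](C)c2cc([C@H]3OC(C)(C)O[C@H]3C)co2)cc(OCc4ccccc4)c1OC | intermediate (not isolated)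
25 | lithium acetylide of 26 (lithioethynyl ether) | COc1cc([C@@H](OC#C[Li])[C@@H](C)c2cc([C@H]3OC(C)(C)O[C@H]3C)co2)cc(OCc4ccccc4)c1OC | intermediate (not isolated)
26 | 2-[(1S,2R)-1-(3-benzyloxy-4,5-dimethoxyphenyl)-1-(ethynyloxy)propan-2-yl]-4-[(4R,5S)-2,2,5-trimethyl-1,3-dioxolan-4-yl]furan | COc1cc([C@@H](OC#C)[C@@H](C)c2cc([C@H]3OC(C)(C)O[C@H]3C)co2)cc(OCc4ccccc4)c1OC | intermediate
27 | oxepine: ring B fused at C3a–C7a to the ring O–C7=C7a–C3a=C4–C5=C6, with (2S,3S) aryl and methyl groups and the dioxolane on C5 | COc1cc([C@H]2OC3=COC=C([C@H]4OC(C)(C)O[C@H]4C)C=C3[C@@H]2C)cc(OCc5ccccc5)c1OC | intermediate (not isolated)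
28 | (2S,3S)-2-(3-benzyloxy-4,5-dimethoxyphenyl)-6,7-epoxy-3-methyl-5-[(4R,5S)-2,2,5-trimethyl-1,3-dioxolan-4-yl]-2,3,6,7-tetrahydrobenzofuran (arene oxide, epoxide face not defined) | COc1cc([C@H]2OC3=C([C@@H]2C)C=C([C@H]4OC(C)(C)O[C@H]4C)C5OC35)cc(OCc6ccccc6)c1OC | intermediate (not isolated)
29 | (2S,3S)-2-(3-benzyloxy-4,5-dimethoxyphenyl)-3-methyl-5-[(4R,5S)-2,2,5-trimethyl-1,3-dioxolan-4-yl]-2,3-dihydrobenzofuran-7-ol | COc1cc([C@H]2Oc3c(O)cc([C@H]4OC(C)(C)O[C@H]4C)cc3[C@@H]2C)cc(OCc5ccccc5)c1OC | intermediate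
30 | (2S,3S)-2-(3-benzyloxy-4,5-dimethoxyphenyl)-7-methoxy-3-methyl-5-[(4R,5S)-2,2,5-trimethyl-1,3-dioxolan-4-yl]-2,3-dihydrobenzofuran | COc1cc([C@H]2Oc3c(OC)cc([C@H]4OC(C)(C)O[C@H]4C)cc3[C@@H]2C)cc(OCc5ccccc5)c1OC | intermediate
31 | (1R,2S)-1-[(2S,3S)-2-(3-benzyloxy-4,5-dimethoxyphenyl)-7-methoxy-3-methyl-2,3-dihydrobenzofuran-5-yl]propane-1,2-diol | COc1cc([C@H]2Oc3c(OC)cc([C@@H](O)[C@H](C)O)cc3[C@@H]2C)cc(OCc4ccccc4)c1OC | intermediate
32 | (1R,2S)-1-[(2S,3S)-2-(3-hydroxy-4,5-dimethoxyphenyl)-7-methoxy-3-methyl-2,3-dihydrobenzofuran-5-yl]propane-1,2-diol | COc1cc([C@H]2Oc3c(OC)cc([C@@H](O)[C@H](C)O)cc3[C@@H]2C)cc(O)c1OC | target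

**Step count**

Total: 18 steps. Longest linear sequence: 15 steps (steps 4 to 18, from 6).

**Steps most likely to fail**

1. Step 14 (making the ynol ether). The hindered secondary potassium alkoxide may add too slowly to dichloroacetylene, or may fragment by retro-addition to aldehyde 2 and a furfuryl anion; excess butyllithium may also metalate furan C5. The fallback avoids the alkoxide and builds the alkyne carbons by carbonyl olefination. It sets out from 22: acetic formic anhydride and pyridine would give the formate ester F1. Wittig-type dichloromethylenation of the formate carbonyl with PPh3 and CCl4 in THF at 60 °C would give the 2,2-dichlorovinyl ether F2. n-BuLi (2.2 equiv, −78 °C) and a methanol quench would then lead through 25 back to 26.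

2. Step 15 (the gold cascade). The gold-activated benzylic ynol ether may lose its electron-rich benzyl group, by C–O ionisation or by a sigmatropic shift onto the trioxygenated ring, faster than furan C2 attacks, so that no phenol forms. The fallback gives up the furan–yne closure: ring A is bought as a benzene and ring B is closed by cationic etherification. It sets out from 2 and 10 and comes back at 31.
   - Commercial 5-bromo-2-hydroxy-3-methoxybenzaldehyde would be protected (MOMCl, i-Pr2NEt) as 5-bromo-3-methoxy-2-(methoxymethoxy)benzaldehyde F3.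
   - TosMIC and t-BuOK, then methanol, would give the arylacetonitrile F4, and KOH the arylacetic acid F5.
   - Pivaloyl chloride, Et3N, LiCl and 10 would give the imide F6.
   - The Bu2BOTf-mediated syn-aldol with 2 would give the aldol adduct F7.
   - LiBH4, then TsCl, then LiEt3BH would give in turn the 1,3-diol F8, the primary tosylate F9 and the methyl carbinol F10.
   - Trifluoroacetic acid in CH2Cl2 at 0 °C would remove the MOM group and close ring B through the p-methoxybenzyl cation to the trans-bromodihydrobenzofuran F11 (C3 fixed by the aldol, C2 set trans under thermodynamic control).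
   - Bromine–lithium exchange (n-BuLi, −78 °C) and acylation with 5 would give the silyl-protected ketone F12, and dilute acetic acid the hydroxy ketone F13.
   - Zn(BH4)2 reduction would give 31, one step before the target.

3. Step 10 (hydride displacement of the tosylate). The alkoxide formed from the free γ-hydroxyl may trigger Grob fragmentation to aldehyde 2 and a vinylfuran, or close an oxetane, before hydride displaces the tosylate. The fallback removes the oxygen by a radical chain and involves no alkoxide. It sets out from 15: I2, PPh3 and imidazole would convert the primary hydroxyl selectively into the primary iodide F14. Bu3SnH with Et3B and air in toluene at 0 °C would reduce the C–I bond, much faster than the furyl C–Br bond, and return to 17.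

**Further compounds**

F1 | step 14 | (1S,2R)-1-(3-benzyloxy-4,5-dimethoxyphenyl)-2-{4-[(4R,5S)-2,2,5-trimethyl-1,3-dioxolan-4-yl]furan-2-yl}propyl formate | COc1cc([C@@H](OC=O)[C@@H](C)c2cc([C@H]3OC(C)(C)O[C@H]3C)co2)cc(OCc4ccccc4)c1OC
F2 | step 14 | 2-[(1S,2R)-1-(3-benzyloxy-4,5-dimethoxyphenyl)-1-(2,2-dichlorovinyloxy)propan-2-yl]-4-[(4R,5S)-2,2,5-trimethyl-1,3-dioxolan-4-yl]furan | COc1cc([C@@H](OC=C(Cl)Cl)[C@@H](C)c2cc([C@H]3OC(C)(C)O[C@H]3C)co2)cc(OCc4ccccc4)c1OC
F3 | step 15 | 5-bromo-3-methoxy-2-(methoxymethoxy)benzaldehyde | COCOc1c(OC)cc(Br)cc1C=O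
F4 | step 15 | 2-[5-bromo-3-methoxy-2-(methoxymethoxy)phenyl]acetonitrile | COCOc1c(OC)cc(Br)cc1CC#N
F5 | step 15 | 2-[5-bromo-3-methoxy-2-(methoxymethoxy)phenyl]acetic acid | COCOc1c(OC)cc(Br)cc1CC(=O)O
F6 | step 15 | (S)-4-benzyl-3-{2-[5-bromo-3-methoxy-2-(methoxymethoxy)phenyl]acetyl}oxazolidin-2-one | COCOc1c(OC)cc(Br)cc1CC(=O)N2C(=O)OC[C@@H]2Cc3ccccc3
F7 | step 15 | (S)-4-benzyl-3-{(2S,3S)-3-(3-benzyloxy-4,5-dimethoxyphenyl)-2-[5-bromo-3-methoxy-2-(methoxymethoxy)phenyl]-3-hydroxypropanoyl}oxazolidin-2-one | COc1cc([C@@H](O)[C@@H](C(=O)N2C(=O)OC[C@@H]2Cc3ccccc3)c4cc(Br)cc(OC)c4OCOC)cc(OCc5ccccc5)c1OC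
F8 | step 15 | (1S,2R)-1-(3-benzyloxy-4,5-dimethoxyphenyl)-2-[5-bromo-3-methoxy-2-(methoxymethoxy)phenyl]propane-1,3-diol | COc1cc([C@@H](O)[C@@H](CO)c2cc(Br)cc(OC)c2OCOC)cc(OCc3ccccc3)c1OC
F9 | step 15 | (2R,3S)-3-(3-benzyloxy-4,5-dimethoxyphenyl)-2-[5-bromo-3-methoxy-2-(methoxymethoxy)phenyl]-3-hydroxypropyl 4-methylbenzenesulfonate | COc1cc([C@@H](O)[C@@H](COS(=O)(=O)c2ccc(C)cc2)c3cc(Br)cc(OC)c3OCOC)cc(OCc4ccccc4)c1OC
F10 | step 15 | (1S,2S)-1-(3-benzyloxy-4,5-dimethoxyphenyl)-2-[5-bromo-3-methoxy-2-(methoxymethoxy)phenyl]propan-1-ol | COc1cc([C@@H](O)[C@@H](C)c2cc(Br)cc(OC)c2OCOC)cc(OCc3ccccc3)c1OC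
F11 | step 15 | (2S,3S)-2-(3-benzyloxy-4,5-dimethoxyphenyl)-5-bromo-7-methoxy-3-methyl-2,3-dihydrobenzofuran | COc1cc([C@H]2Oc3c(OC)cc(Br)cc3[C@@H]2C)cc(OCc4ccccc4)c1OC
F12 | step 15 | (S)-1-[(2S,3S)-2-(3-benzyloxy-4,5-dimethoxyphenyl)-7-methoxy-3-methyl-2,3-dihydrobenzofuran-5-yl]-2-(triethylsilyloxy)propan-1-one | COc1cc([C@H]2Oc3c(OC)cc(C(=O)[C@H](C)O[Si](CC)(CC)CC)cc3[C@@H]2C)cc(OCc4ccccc4)c1OC
F13 | step 15 | (S)-1-[(2S,3S)-2-(3-benzyloxy-4,5-dimethoxyphenyl)-7-methoxy-3-methyl-2,3-dihydrobenzofuran-5-yl]-2-hydroxypropan-1-one | COc1cc([C@H]2Oc3c(OC)cc(C(=O)[C@H](C)O)cc3[C@@H]2C)cc(OCc4ccccc4)c1OC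
F14 | step 10 | (1S,2R)-1-(3-benzyloxy-4,5-dimethoxyphenyl)-2-(4-bromofuran-2-yl)-3-iodopropan-1-ol | COc1cc([C@@H](O)[C@@H](CI)c2cc(Br)co2)cc(OCc3ccccc3)c1OC
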